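(The numbers in the tables stem from a simulated flask with made-up constants, noise included.)

Begin at early times: divide a run's first reading of target by its time and call that the early slope, s.

common to all: free catalyst 0.0400 M
- Sunday's: substrate 0.400 M; coupling partner 0.440 M
- Wednesday's: substrate 0.200 M; coupling partner 0.240 M
- Saturday's: substrate 0.200 M; coupling partner 0.440 M
- Monday's: substrate 0.400 M; coupling partner 0.150 M; time 58 min

| run | time / min | [target] / M |
|---|---|---|
| Sunday's run | 9.7 | 0.0294 |
| Sunday's run | 19 | 0.0487 |
| Sunday's run | 29 | 0.0655 |
| Sunday's run | 39 | 0.0772 |
| Sunday's run | 48 | 0.0827 |
| Sunday's run | 58 | 0.0908 |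
| Wednesday's run | 9.7 | 0.0244 |
| Wednesday's run | 19 | 0.0435 |
| Wednesday's run | 29 | 0.0541 |
| Wednesday's run | 39 | 0.0591 |
| Wednesday's run | 48 | 0.0650 |
| Wednesday's run | 58 | 0.0659 |
| Saturday's run | 9.7 | 0.0341 |
| Saturday's run | 19 | 0.0594 |
| Saturday's run | 29 | 0.0751 |
| Saturday's run | 39 | 0.0825 |
| Saturday's run | 48 | 0.0856 |
| Saturday's run | 58 | 0.0851 |

(each reading ± 0.001 M)

- Overall: substrate + coupling partner -> target, with free catalyst as catalyst.
- Constant volume, constant temperature.
- Bound and free are read together.
- An order is taken over about fifteen percent of the charge, up and down.

- reaction order in [substrate] at the outset, round the charge of the Sunday's run, defined at two percent of the substrate turned into target (one fixed amount of target, the same in the runs compared)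
- reaction order in [coupling partner] at the outset, round the charge of the Sunday's run, defined at two percent of the substrate turned into target
- target in the Monday's run at 58 min, as a share of the substrate charged

Sunday's run has s = 0.00303 M/min. Divide its target at 58 min by s, which gives 30.0 min, and name this the working time W: the minutes at the early rate that the yield is worth. Assume that Monday's run, with Sunday's substrate and catalyst charges, keeps this W. Then scale s alone.

Bound from above, loosely. Monday's run charges less coupling partner than substrate, so the coupling partner is the limiting reagent and caps target at 37.5% of the substrate charged.

Now tighten. Wednesday's and Saturday's runs share a substrate charge, and their first readings, with their scatter, give a reading of the order in coupling partner of n = 0.552. Scaling Sunday's s down to Monday's charge with exponent n gives my assumed upper edge of 12.5%. Proportional scaling, my assumed limit, gives a lower edge of 7.74%. My own commitment takes the exponent midway, 0.776, and gives 9.85%.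

The forecast gives −0.35 in substrate, 0.5 in coupling partner and 11.5% for Monday's run, reasoning “With a lifetime near 30 min and some coupling-partner depletion”. That yield lies inside my bracket, higher than my midway figure.

The flask gives 9.38% for Monday's run, inside my bracket and lower than my midway figure, with orders of −0.55 in substrate and 0.81 in coupling partner at Sunday's charge.

    free catalyst + substrate ⇌ catalyst-substrate complex, settled at all times (15.50 /M)
    free catalyst + coupling partner ⇌ catalyst-reagent complex, settled at all times (2.050 /M)
    catalyst-substrate complex + catalyst-reagent complex → target + 2 free catalyst (23.94 /M/min)
    target → decomposed product (0.01626 /min)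
    free catalyst + coupling partner → spent catalyst + coupling partner (0.08160 /M/min)

Turn W around: if Monday's run kept W, its yield of 0.0375 M divided by W asks for an early slope of 0.00125 M/min, which against Sunday's s is an exponent of 0.821 over the step from Sunday's to Monday's charge of coupling partner. Carried to Wednesday's run, W times its early slope gives 0.0754 M, and the reading at 58 min is 0.0659 M.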